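One point of single product in the larch flask is 5.00 × 10⁻⁴ M, and if each product takes up one reagent, it is the same amount of reagent. The 22.2% read at 8.00 min therefore holds 21.1% of the reagent charge. This is the capture share: product formed, times substrate charged, divided by reagent charged.

- larch: substrate 0.050 M (in portions, 2); reagent 0.0525 M; the very flask that is asked about, followed so far; portions every 15 s
- flask: substrate 0.050 M (in portions, 2); reagent 0.0525 M; time 25 min; the portions of substrate follow each other after 15 s, the first at the start

- larch (time / min: substrate / %, single product / %): 0.667: 84.0, 16.5; 1.00: 80.8, 19.5; 2.00: 78.4, 21.6; 4.00: 77.7, 22.2; 8.00: 77.3, 22.2

(each reading ± 0.3 percentage points)

- why nothing more happens at 25 min, or that something still does (the reagent has run out first / it is still moving / all of the substrate has reacted)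
- part of the substrate gone at 25 min
- the single product standing at 25 min, as a percentage of the substrate charged

- the reaction counts as stopped when no species that holds the substrate changes by six tenths of a point or more over the second half of the time

The first estimate for the larch flask is that it has stopped, with the product staying where it stands. One objection is that the substrate still fell 0.4 percentage points between 4.00 min and 8.00 min. Continued evenly, that creep gives 1.3 points over the last 12.5 min, beyond the stopping margin. But each reading scatters by 0.3 points, and the product reads 22.2% and then 22.2%, so the creep is not established.

A harder objection: the capture share leaves 0.0414 M of reagent unaccounted for, and if that stood in the larch flask, the reaction ought to go on. Yet the substrate's fall per minute between 0.667 min and 1.00 min, set over that between 2.00 min and 4.00 min, reads as a ratio of 27.5, larger than the ratio 1.07 of the substrate readings at 0.667 min and 2.00 min, so the unaccounted reagent has probably left by another route. The reckoning here keeps the product at 22.2% and puts conversion between that figure and 22.7%.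

The forecast says the reagent has run out first, with 22.6% gone and 22.4% standing. Its ground: “the active reagent must be disappearing by some route that leaves no substrate-derived species”. Its product figure stands slightly higher than the one reckoned here.

The larch flask gives this answer: the reagent has run out first, with 0% of the reagent left, 22.4% of the substrate gone and 22.3% of single product standing at 25 min.

    substrate + reagent → single product + by-product (k = 0.540 /M/s)
    reagent + single product → bis adduct + by-product (k = 0.00930 /M/s)
    reagent + bis adduct → tris adduct + by-product (k = 3.30 /M/s)
    reagent + tris adduct → tetra adduct + by-product (k = 1.30 /M/s)
    2 reagent → self-condensation product (k = 1.80 /M/s)
    tris adduct → over-reaction product (k = 7.80 × 10⁻⁵ /s)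

At 25.0 min the larch flask holds 0% of its reagent, less than the 78% of its substrate, and the reagent, charged at 1.05 equivalents, is the limiting reagent. The neighbour flask with 0.085 M of substrate and the same reagent charge has a capture share of 28.4%, higher than the 21.1% read for the larch flask at 8.00 min, while its single product stands at 17.6% of its larger charge.

(The readings are simulated for an exercise; the scatter is artificial.)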